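**Retrosynthetic overview**
- The target comes from its 3,19-diol acid by acetylation of the primary 19-hydroxyl; the diol acid comes from a methyl ester / 19-PMB ether by hydrolysis and PMB removal.
- Ring A is closed last through the C3–C4 bond: divalent titanocene couples the C3 aldehyde with the C4=C18 alkene of a monocyclic seco-aldehyde, and protonolysis of the oxatitanacycle gives the 3-hydroxyl and the C18 methyl.
- Enabling feature: in ring A the 3-hydroxyl (C3) and the C18 methyl (C4) are cis on adjacent carbons with the C19 CH2O group anti at the quaternary C4 (a cis-2-methylcyclohexanol unit), and the two arms sit trans-diequatorial on C10 and C5 of ring B.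
- The seco-aldehyde comes from a carvone-derived dienyl triflate: Negishi coupling installs the complete (E)-side chain at C9, and a 1,4-hydrogenation sets the 9-hydrogen and the Δ7 alkene; the aldehyde is unmasked from a silylpropargyl group.
- Ring B with C5 is (S)-carvone; C10 is built by two α′-alkylations and the C19 oxygen by ene chlorination and etherification of the isopropenyl group; ring order: B (from carvone), then A.

Key step: step 12

Remark: labdane numbering is used for every intermediate (ring A = C1–C5, C10; ring B = C5–C10; side chain C11–C16; C17 on C8, C18 and C19 on C4, C20 on C10), and α/β refer to the usual drawing, in which the C20 methyl of this ent-labdane is α.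

Step 1
Reactants: 1 but-3-yn-1-ol
Product: 3 methyl (E)-5-hydroxy-3-methylpent-2-enoate, via alkenylalane 2 (not isolated)
Conditions: AlMe3 (3 equiv), Cp2ZrCl2 (25 mol %), CH2Cl2, 0 °C to rt; then ClCO2Me, 0 °C; aq. HCl work-up
Reagents that add atoms: trimethylaluminium, C[Al](C)C; methyl chloroformate, COC(=O)Cl
Why: Zirconium-catalysed carboalumination adds methyl and aluminium syn across the alkyne with aluminium on the terminal carbon, and acylation of the alkenylalane with retention fixes the (E)-trisubstituted enoate.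

Step 2
Reactants: 3 methyl (E)-5-hydroxy-3-methylpent-2-enoate
Product: 4 methyl (E)-5-iodo-3-methylpent-2-enoate
Conditions: I2, PPh3, imidazole, CH2Cl2, 0 °C
Reagents that add atoms: iodine, II
Why: Appel iodination of the primary alcohol runs under near-neutral conditions that should leave the enoate geometry untouched.

Step 3
Reactants: 5 (S)-(+)-carvone
Product: 7 6-methylcarvone (C6 epimers), via lithium enolate 6 (not isolated)
Conditions: LiN(iPr)2, THF, −78 °C; then MeI, −78 to 0 °C
Reagents that add atoms: iodomethane, CI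
Why: Kinetic deprotonation of the enone takes place at the α′-carbon (C10 in labdane numbering) and enolate alkylation installs the future C20 methyl; the configuration of this centre is erased again in step 4.

Step 4
Reactants: 7 6-methylcarvone
Product: 9 (5R,6R)-2,6-dimethyl-5-(prop-1-en-2-yl)-6-[3-(triisopropylsilyl)prop-2-yn-1-yl]cyclohex-2-en-1-one, via lithium enolate 8 (not isolated)
Conditions: LiN(iPr)2, THF, −78 to −20 °C; then 3-bromo-1-(triisopropylsilyl)prop-1-yne, DMPU, −78 °C to rt
Reagents that add atoms: 3-bromo-1-(triisopropylsilyl)prop-1-yne, BrCC#C[Si](C(C)C)(C(C)C)C(C)C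
Why: Enolate alkylation with the reactive propargylic bromide should occur on the face opposite to the neighbouring isopropenyl group, which sets the quaternary C10 with the C1–C3 arm trans and the methyl cis to the C4 unit.

Step 5
Reactants: 9 silylpropargyl enone
Product: 10 allylic chloride (isopropenyl group converted into 3-chloroprop-1-en-2-yl)
Conditions: Ca(OCl)2, solid CO2, CH2Cl2/H2O, 0 °C
Reagents that add atoms: calcium hypochlorite, [Ca+2].[O-]Cl.[O-]Cl
Why: Ene-type chlorination by hypochlorous acid is selective for the electron-rich 1,1-disubstituted alkene over the enone and the silylalkyne and moves the double bond into the former methyl group, giving the C4=C18 / C19–Cl unit.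

Step 6
Reactants: 10 allylic chloride
Product: 11 PMB ether (C19–OPMB)
Conditions: 4-methoxybenzyl alcohol, NaH, Bu4NI (cat.), THF/DMF, 0 °C to rt
Reagents that add atoms: 4-methoxybenzyl alcohol, COc1ccc(CO)cc1
Why: Williamson ether synthesis on the primary allylic chloride installs the C19 oxygen as an ether that is a poor leaving group in the organometallic steps ahead, and the enone has no α′-hydrogen left to enolise.

Step 7
Reactants: 11 PMB ether
Product: 13 dienyl triflate (6,8-dien-9-yl trifluoromethanesulfonate), via potassium dienolate 12 (not isolated)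
Conditions: KN(SiMe3)2, THF, −78 °C; then PhNTf2, −78 to 0 °C
Reagents that add atoms: N-phenylbis(trifluoromethanesulfonimide), O=S(=O)(N(c1ccccc1)S(=O)(=O)C(F)(F)F)C(F)(F)F
Why: With C10 quaternary the only acidic position is the γ-carbon C6, so deprotonation gives the linear dienolate and O-triflation gives the alkenyl triflate at C9.

Step 8
Reactants: 13 dienyl triflate; 4 methyl (E)-5-iodo-3-methylpent-2-enoate
Product: 15 triene ester (side chain on C9 of the 6,8-diene), via alkylzinc iodide 14 (not isolated)
Conditions: 4, Zn dust, LiCl, THF, 40 °C; then 13, PdCl2(dppf) (5 mol %), THF/NMP, 55 °C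
Reagents that add atoms: none
Why: Negishi coupling of the ester-tolerant primary alkylzinc reagent with the alkenyl triflate joins the complete (E)-configured side chain to C9 while that carbon is still sp2 and the adjacent quaternary C10 is least felt.

Step 9
Reactants: 15 triene ester
Product: 16 methyl (5S,9R,10S,13E)-19-[(4-methoxybenzyl)oxy]-3-(triisopropylsilyl)-3,4-secolabda-4(18),7,13-trien-2-yn-15-oate
Conditions: (η6-naphthalene)Cr(CO)3 (20 mol %), H2 (50 atm), THF, 45 °C
Reagents that add atoms: none
Why: Chromium tricarbonyl-catalysed 1,4-hydrogenation of the cisoid homoannular diene should add both hydrogens from the β face, opposite to the pseudoaxial C20 methyl, giving the Δ7 alkene and the 9β-hydrogen (C11 equatorial) without reducing isolated alkenes.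

Step 10
Reactants: 16 silylalkyne ester
Product: 17 methyl (5S,9R,10S,13E)-19-[(4-methoxybenzyl)oxy]-3,4-secolabda-4(18),7,13-trien-2-yn-15-oate
Conditions: Bu4NF, AcOH, THF, 0 °C to rt
Reagents that add atoms: none
Why: Fluoride-induced protodesilylation frees the terminal alkyne, with acetic acid buffering the medium to protect the methyl ester.

Step 11
Reactants: 17 terminal alkyne
Product: 18 methyl (5S,9R,10S,13E)-19-[(4-methoxybenzyl)oxy]-3-oxo-3,4-secolabda-4(18),7,13-trien-15-oate
Conditions: [CpRu(MeCN)3]PF6 (5 mol %), 5,5′-bis(trifluoromethyl)-2,2′-bipyridine (5 mol %), NMP/H2O, 25 °C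
Reagents that add atoms: water, O
Why: Ruthenium-catalysed aldehyde-selective hydration of the terminal alkyne through a vinylidene intermediate delivers the C3 aldehyde directly and should leave alkenes, ether and ester untouched.

Step 12
Reactants: 18 seco-aldehyde
Product: 20 methyl (3S,4R,5S,9R,10S,13E)-3-hydroxy-19-[(4-methoxybenzyl)oxy]labda-7,13-dien-15-oate, via oxatitanacycle 19 (not isolated)
Conditions: Cp2Ti(PMe3)2 (1.2 equiv), toluene, rt to 60 °C; then HCl (2 M in Et2O), 0 °C
Reagents that add atoms: none
Why: Proposed new method: loss of PMe3 from Cp2Ti(PMe3)2 gives divalent titanocene, which binds the C3 aldehyde as an η2 complex and inserts the pendant C4=C18 alkene into the Ti–C3 bond so that C3 bonds to the internal carbon C4 and titanium to the terminal carbon C18 (oxatitanacyclopentane 19), and protonolysis of the Ti–O and Ti–C18 bonds releases the 3-hydroxyl and the C18 methyl; the closest known reaction type is the titanocene-mediated reductive cyclization of δ,ε- and ε,ζ-unsaturated aldehydes and ketones to cis-2-methylcycloalkanols, extended here to a 1,1-disubstituted alkene that becomes a quaternary carbon. Ring A closes in a 6-exo-trig migratory insertion while the five-membered metallacycle forms in the same event. C3 and C4 are both controlled by the metallacycle, which must be cis-fused to ring A and should lie on the β face away from the axial C20 methyl, placing O3 axial (β), C18 equatorial (β) and the C19 CH2OPMB group axial (α). The step needs chemoselectivity for the aldehyde and the 1,1-disubstituted alkene over the enoate and the Δ7 alkene, regioselectivity for C3–C4 over C3–C18 bonding and facial selectivity; these should be secured by the higher π-acidity of the aldehyde, by titanium taking the unhindered CH2 terminus in a six- rather than seven-membered closure, and by the trans-diequatorial arms on ring B next to the angular methyl.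

Step 13
Reactants: 20 PMB ether
Product: 21 methyl (3S,4R,5S,9R,10S,13E)-3,19-dihydroxylabda-7,13-dien-15-oate
Conditions: DDQ, CH2Cl2/pH 7 buffer, 0 °C
Reagents that add atoms: none
Why: Oxidative cleavage of the PMB ether frees the C19 alcohol, and the 3-hydroxyl, being anti (trans-diaxial) to C19, cannot trap the intermediate oxocarbenium ion as a cyclic acetal.

Step 14
Reactants: 21 diol ester
Product: 22 (3S,4R,5S,9R,10S,13E)-3,19-dihydroxylabda-7,13-dien-15-oic acid
Conditions: LiOH, THF/MeOH/H2O, 40 °C; then 1 M HCl
Reagents that add atoms: lithium hydroxide, [Li+].[OH-]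
Why: Saponification of the methyl enoate is placed before the acetate is introduced so that no differentiation of two esters is needed.

Step 15
Reactants: 22 diol acid
Product: 23 (3S,4R,5S,9R,10S,13E)-19-acetoxy-3-hydroxylabda-7,13-dien-15-oic acid (CNP0325522.1)
Conditions: Ac2O (2.2 equiv), pyridine, CH2Cl2, −20 to 0 °C; then H2O, NaHCO3, THF, rt; acidification
Reagents that add atoms: acetic anhydride, CC(=O)OC(C)=O
Why: The primary 19-hydroxyl should be acylated much faster than the axial secondary 3-hydroxyl flanked by the quaternary C4, and the mixed anhydride formed at C15 is hydrolysed in the aqueous work-up.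

**Compound list**
1 | but-3-yn-1-ol | C#CCCO | starting material
2 | alkenylalane, (E)-[4-(dimethylalumanyloxy)-2-methylbut-1-en-1-yl]dimethylalane | C[Al](C)/C=C(\C)CCO[Al](C)C | intermediate
3 | methyl (E)-5-hydroxy-3-methylpent-2-enoate | OCC/C(C)=C/C(=O)OC | intermediate
4 | methyl (E)-5-iodo-3-methylpent-2-enoate | ICC/C(C)=C/C(=O)OC | intermediate
5 | (S)-(+)-carvone, (5S)-2-methyl-5-(prop-1-en-2-yl)cyclohex-2-en-1-one | CC(=C)[C@H]1CC=C(C)C(=O)C1 | starting material
6 | lithium enolate of 5 (lithium 6-methyl-3-(prop-1-en-2-yl)cyclohexa-1,5-dien-1-olate, ring stereocentre as in 5) | CC(=C)[C@H]1CC=C(C)C(O[Li])=C1 | intermediate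
7 | 6-methylcarvone, (5S)-2,6-dimethyl-5-(prop-1-en-2-yl)cyclohex-2-en-1-one, mixture of C6 epimers | CC(=C)[C@H]1CC=C(C)C(=O)C1C | intermediate
8 | lithium enolate of 7 (lithium 2,6-dimethyl-3-(prop-1-en-2-yl)cyclohexa-1,5-dien-1-olate) | CC(=C)[C@H]1CC=C(C)C(O[Li])=C1C | intermediate
9 | (5R,6R)-2,6-dimethyl-5-(prop-1-en-2-yl)-6-[3-(triisopropylsilyl)prop-2-yn-1-yl]cyclohex-2-en-1-one (silylpropargyl trans to isopropenyl; H-5 β, C20 methyl α) | CC(=C)[C@H]1CC=C(C)C(=O)[C@]1(C)CC#C[Si](C(C)C)(C(C)C)C(C)C | intermediate
10 | allylic chloride: 9 with the isopropenyl group replaced by 3-chloroprop-1-en-2-yl, ring stereocentres as in 9 | ClCC(=C)[C@H]1CC=C(C)C(=O)[C@]1(C)CC#C[Si](C(C)C)(C(C)C)C(C)C | intermediate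
11 | PMB ether: 5-{3-[(4-methoxybenzyl)oxy]prop-1-en-2-yl}-2,6-dimethyl-6-[3-(triisopropylsilyl)prop-2-yn-1-yl]cyclohex-2-en-1-one, ring stereocentres as in 9 | COc1ccc(COCC(=C)[C@H]2CC=C(C)C(=O)[C@]2(C)CC#C[Si](C(C)C)(C(C)C)C(C)C)cc1 | intermediate
12 | potassium dienolate of 11 (O–K on C9, 6,8-diene) | COc1ccc(COCC(=C)[C@H]2C=CC(C)=C(O[K])[C@]2(C)CC#C[Si](C(C)C)(C(C)C)C(C)C)cc1 | intermediate
13 | dienyl triflate: cyclohexa-1,3-diene with OTf on C9 and methyl on C8, C5 and C10 substituents as in 11 | COc1ccc(COCC(=C)[C@H]2C=CC(C)=C(OS(=O)(=O)C(F)(F)F)[C@]2(C)CC#C[Si](C(C)C)(C(C)C)C(C)C)cc1 | intermediate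
14 | alkylzinc iodide, [(E)-5-methoxy-3-methyl-5-oxopent-3-en-1-yl]zinc iodide | I[Zn]CC/C(C)=C/C(=O)OC | intermediate
15 | triene ester: 13 with OTf replaced by the (E)-CH2CH2C(CH3)=CHCO2Me chain | COc1ccc(COCC(=C)[C@H]2C=CC(C)=C(CC/C(C)=C/C(=O)OC)[C@]2(C)CC#C[Si](C(C)C)(C(C)C)C(C)C)cc1 | intermediate
16 | methyl (5S,9R,10S,13E)-19-[(4-methoxybenzyl)oxy]-3-(triisopropylsilyl)-3,4-secolabda-4(18),7,13-trien-2-yn-15-oate (H-5 β, H-9 β, C20 α) | COc1ccc(COCC(=C)[C@H]2CC=C(C)[C@@H](CC/C(C)=C/C(=O)OC)[C@]2(C)CC#C[Si](C(C)C)(C(C)C)C(C)C)cc1 | intermediate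
17 | methyl (5S,9R,10S,13E)-19-[(4-methoxybenzyl)oxy]-3,4-secolabda-4(18),7,13-trien-2-yn-15-oate | COc1ccc(COCC(=C)[C@H]2CC=C(C)[C@@H](CC/C(C)=C/C(=O)OC)[C@]2(C)CC#C)cc1 | intermediate
18 | methyl (5S,9R,10S,13E)-19-[(4-methoxybenzyl)oxy]-3-oxo-3,4-secolabda-4(18),7,13-trien-15-oate | COc1ccc(COCC(=C)[C@H]2CC=C(C)[C@@H](CC/C(C)=C/C(=O)OC)[C@]2(C)CCC=O)cc1 | intermediate
19 | oxatitanacycle: titanocene bonded to O3 and C18, five-membered ring cis-fused to ring A at C3–C4 on the β face | COc1ccc(COC[C@@]3(C[Ti+2]4)[C@H]2CC=C(C)[C@@H](CC/C(C)=C/C(=O)OC)[C@]2(C)CC[C@@H]3O4)cc1.c1cc[cH-]c1.c1cc[cH-]c1 | intermediate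
20 | methyl (3S,4R,5S,9R,10S,13E)-3-hydroxy-19-[(4-methoxybenzyl)oxy]labda-7,13-dien-15-oate | COc1ccc(COC[C@@]3(C)[C@H]2CC=C(C)[C@@H](CC/C(C)=C/C(=O)OC)[C@]2(C)CC[C@@H]3O)cc1 | intermediate
21 | methyl (3S,4R,5S,9R,10S,13E)-3,19-dihydroxylabda-7,13-dien-15-oate | OC[C@@]1(C)[C@H]2CC=C(C)[C@@H](CC/C(C)=C/C(=O)OC)[C@]2(C)CC[C@@H]1O | intermediate
22 | (3S,4R,5S,9R,10S,13E)-3,19-dihydroxylabda-7,13-dien-15-oic acid | OC[C@@]1(C)[C@H]2CC=C(C)[C@@H](CC/C(C)=C/C(=O)O)[C@]2(C)CC[C@@H]1O | intermediate
23 | (3S,4R,5S,9R,10S,13E)-19-acetoxy-3-hydroxylabda-7,13-dien-15-oic acid (CNP0325522.1) | CC(=O)OC[C@@]1(C)[C@H]2CC=C(C)[C@@H](CC/C(C)=C/C(=O)O)[C@]2(C)CC[C@@H]1O | target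

**Step count and risks**

Total step count: 15. Longest linear sequence: 13 steps (steps 3–15, from 5 to 23).

Steps most likely to fail:

1. Step 12 (proposed new method). The 1,1-disubstituted alkene may fail to insert next to the forming quaternary centre, the aldehyde may undergo reductive dimerisation on titanium, or the allylic ether oxygen may be lost by β-elimination from the alkene complex. The fallback uses known chemistry, sets out from 18 and comes back at 20. Iron-hydride hydrogen-atom transfer to the C4=C18 alkene (Fe(acac)3, PhSiH3, EtOH/ethylene glycol, 60 °C) should give the tertiary C4 radical, which closes 6-exo onto the C3 aldehyde to the cyclised carbinol mixture F1. Oxidation with DMP should give the 3-ketone F2, at which stage the unwanted C4 epimer is removed by chromatography. LiBH(s-Bu)3 (THF, −78 °C) then delivers hydride from the equatorial direction and should give the axial alcohol 20.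

2. Step 9. Coordination of the hindered diene to chromium may be slow, a 1,5-hydrogen shift of the diene may precede reduction, or the silylalkyne or the enoate may be partly reduced. The fallback sets out from 11 and comes back at 16. Addition of CH2=CHMgBr/CeCl3 to the C9 ketone from the β face and trapping with ClCO2Me should give the tertiary bis-allylic carbonate F3. Palladium-catalysed formate reduction (Pd(OAc)2, PBu3, HCO2NH4, dioxane, 80 °C), in which palladium ionises anti to the carbonate and passes hydride to C9 from the β face, should give the 9-vinyl compound F4 with the Δ7 alkene. Rhodium-catalysed hydroboration of the vinyl group (RhCl(PPh3)3, pinacolborane) should give the primary boronate F5. Suzuki–Miyaura coupling with methyl (E)-3-iodobut-2-enoate (COC(=O)/C=C(\C)I; Pd(OAc)2, SPhos, K3PO4, toluene/H2O) returns to 16.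

3. Step 15. The 3-hydroxyl may be acylated along with the 19-hydroxyl, or the mixed anhydride at C15 may survive work-up. The fallback sets out from 21 and comes back at 23. Acetylation of the diol ester 21 (Ac2O, pyridine, 0 °C), where no free acid is present, should give the 19-acetate methyl ester F6. SN2 demethylation with LiI in refluxing EtOAc cleaves the methyl ester at its methyl carbon, should leave the acetate, and returns 23.

Further compounds
F1 | step 12 | methyl (13E)-3-hydroxy-19-[(4-methoxybenzyl)oxy]labda-7,13-dien-15-oate, mixture of C3 and C4 epimers | COc1ccc(COCC3(C)[C@H]2CC=C(C)[C@@H](CC/C(C)=C/C(=O)OC)[C@]2(C)CCC3O)cc1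
F2 | step 12 | methyl (4R,5S,9R,10S,13E)-19-[(4-methoxybenzyl)oxy]-3-oxolabda-7,13-dien-15-oate | COc1ccc(COC[C@@]3(C)[C@H]2CC=C(C)[C@@H](CC/C(C)=C/C(=O)OC)[C@]2(C)CCC3=O)cc1
F3 | step 9 | tertiary bis-allylic methyl carbonate of 11 (C9: vinyl β, OCO2Me α) | COc1ccc(COCC(=C)[C@H]2CC=C(C)[C@](OC(=O)OC)(C=C)[C@]2(C)CC#C[Si](C(C)C)(C(C)C)C(C)C)cc1
F4 | step 9 | 9-vinyl compound (vinyl α, H-9 β, Δ7) | COc1ccc(COCC(=C)[C@H]2CC=C(C)[C@@H](C=C)[C@]2(C)CC#C[Si](C(C)C)(C(C)C)C(C)C)cc1
F5 | step 9 | primary pinacol boronate (C12–Bpin) | COc1ccc(COCC(=C)[C@H]2CC=C(C)[C@@H](CCB3OC(C)(C)C(C)(C)O3)[C@]2(C)CC#C[Si](C(C)C)(C(C)C)C(C)C)cc1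
F6 | step 15 | methyl (3S,4R,5S,9R,10S,13E)-19-acetoxy-3-hydroxylabda-7,13-dien-15-oate | CC(=O)OC[C@@]1(C)[C@H]2CC=C(C)[C@@H](CC/C(C)=C/C(=O)OC)[C@]2(C)CC[C@@H]1O
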